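The runs come from a simulation on assumed constants, noise included.

How much E should we charge to the racemate of G and Z, with single-handed X, to get the most L in 25 d? The next run goes to one of the recipes below.

| flask | G | Z | E | X | remark | time |
|---|---|---|---|---|---|---|
| spring | 0.050 M | 0.050 M | 0.032 M | 25 µM | run made earlier |  |
| noon | 0.050 M | 0.050 M | 0.52 M | 25 µM | run made earlier |  |
| larch | 0.050 M | 0.050 M | 0.0500 M | 25 µM |  | 25 d |
| ash | 0.050 M | 0.050 M | 0.100 M | 25 µM |  | 25 d |
| maple | 0.050 M | 0.050 M | 0.200 M | 25 µM |  | 25 d |
| cedar | 0.050 M | 0.050 M | 0.400 M | 25 µM |  | 25 d |
| elm | 0.050 M | 0.050 M | 0.800 M | 25 µM |  | 25 d |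

- spring (time / d: L / %): 2.08: 8.5; 3.00: 10.0; 6.00: 16.3; 10.0: 19.9; 15.0: 18.5; 25.0: 18.5
- noon (time / d: L / %): 2.08: 48.8; 3.00: 52.4; 6.00: 53.6; 10.0: 54.4; 15.0: 54.0; 25.0: 54.8

(scatter of a reading: 1 percentage point)

- X is single-handed; G and Z are mirror images of each other, charged as a racemate, each of them at the stated concentration
- the numbers in the tables scatter by 1 percentage point (one standard deviation)
- "hardly changes" means that all values lie within two and a half points (for a concentration: within two and a half percent of the largest)

1. amount of L at the end, in percent of the G and Z together charged for larch, ash, maple, cedar, elm, in this order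
2. the shape of the row from first to last (falls all the way / falls, then rises / rises all the way / hardly changes / rises, then falls)

We reckon from the end state. Spring was charged with E at 32.0% of G and Z together and levels off from 10.0 d on. We take it that E has been consumed there, one E per substrate, and that the part not found as L went with Z to a product we do not read. Those late readings give 59.3% as the L share, the L formed per E consumed, a selectivity in the plain sense.

Noon, with E at 520% of the substrate, levels off with L above G's own charge, so some Z must pass over to G. If its substrate is consumed, noon reads an L share of 54.4%, lower than spring's.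

So L is the L share times the E consumed. Our reckoning gives larch 29.6%. Ash, with E equal to the substrate, gets 59.3% by this reckoning if its E is consumed, which its slow tail may not reach in the time. Maple has twice the E the substrate needs and less E than noon, so we expect it to finish with a share above noon's. Elm carries more E than noon, and we place it below noon's level. We expect a row that rises, then falls, and we would charge maple.

The forecast differs: 27%, 41%, 50.5%, 53.5%, 57%, a row that rises all the way, on the ground that “X evidently dies”. Its row points to elm.

The flask gives 30.4%, 52.8%, 56.7%, 53.9%, 52.1%: the row rises, then falls, with maple highest.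

    G ⇌ Z (k = 0.00840 h⁻¹)
    E + X + Z → X + D (k = 5900 L² mol⁻² h⁻¹)
    E + X + G → X + L (k = 10000 L² mol⁻² h⁻¹)
    2 X ⇌ Q, settled at all times (K = 19000 L mol⁻¹)

In larch, G passes to Z with a half-life of 3.4 d, forward step alone, against 7.3 d for G by reaction at 2.67 d, and after 25.0 d G and Z stand level at 25.3% and 25.4%. With 1.2% of its E left, the L share read from spring gives larch 29.3% against 30.4% found. In ash after 250 d, with E down to 1.32% of its charge, the L share read from spring gives 58.5%, and L stands at 59.5%.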